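## Structural features

The target 16 is a depside: ring A and ring B are joined only through one aryl ester, with no fused or bridged ring and no stereocentre, so nothing stereochemical has to be set. Ring A is an acetophenone that, counted from the acetyl-bearing carbon as C1, carries oxygen on C2, C3 and C4, hydrogen on C5 and the pentyl chain on C6. The ester oxygen is the central one (O3), para to the pentyl group and flanked by two free hydroxyls. Ring B is a 4-hydroxy-2-methoxy-6-propylbenzoyl unit whose carbonyl carbon sits between the methoxy and the propyl group. The fragile elements are the aryl ester (hydrolysis, and migration to a neighbouring ring A hydroxyl under base), the electron-rich phenols (oxidation), the aryl methyl ketone (enolisation, reduction) and the single methyl ether, which must survive the unmasking of three phenols. The real difficulty is to make an ester between a 2,6-disubstituted aroyl carbon and a phenol oxygen that itself has two ortho substituents, and to tell the central oxygen of ring A apart from its two neighbours. The key step uses the fact that the ester carbonyl is one carbon lying between C1 of ring B and O3 of ring A: it is delivered as carbon monoxide to a palladium-bound ring B, so the crowded acyl electrophile is generated on the metal and never handled as a free acid. Both rings descend from 5-alkylresorcinols, in which the site between the two oxygens (most acidic) and the sites between an oxygen and the alkyl chain (most nucleophilic) can be addressed separately.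

## Logic of the disconnections

16 to 15. The three phenolic O–H groups of 16 are traced back to O–CH2Ph bonds in 15. This postpones every free phenol to the last step, so the ester never meets base while a neighbouring hydroxyl is free, and it keeps the one methyl ether distinct from the removable ethers. The forward step must cleave three benzylic C–O bonds without touching the ketone or the ester; neutral hydrogenolysis meets this.

15 to 4, 14 and 13. The bond from C1 of ring B to the carbonyl carbon and the bond from that carbon to O3 of ring A are cut together. This is the one place where the molecule falls into two arenes of similar size plus a one-carbon gas, and it removes the need for a hindered benzoic acid. The forward step demands carbon monoxide insertion before C–O bond formation, a single free hydroxyl in 13, and a halide in 4 reactive enough for oxidative addition at a di-ortho-substituted carbon.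

13 to 10. The ring-to-acetyl bond is cut back to a C–Br bond. An acid-promoted acylation is avoided on purpose: a benzyl ether next to a new ketone is at risk with Lewis acids, and the free hydroxyl would be acylated first. The forward step needs halogen–metal exchange in the presence of an O–H (two equivalents of base) and an acyl donor that stops at the ketone.

10 to 9. The C–Br bond is cut. In 9 the only open ring positions are two equivalent ones, each ortho to one benzyloxy group and para to the other, so no regiochemical question arises. The forward step needs a mild bromine electrophile in one equivalent that does not oxidise the phenol.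

9 to 6 (through 8 and 7). The C–O bond at the central carbon is cut. The hydrogen between the two benzyloxy groups of 6 is the most acidic on the ring, so the oxygen can be introduced by lithiation, borylation and oxidation. The forward step must metalate the ring and not the benzylic CH2, and must oxidise the C–B bond without base.

6 to 5. Two O–benzyl bonds are cut, leading to a commercial symmetric diol; the forward step is a double etherification.

4 to 3. One O–benzyl bond is cut. The hydroxyl it frees is the group that controls the preceding iodination, so it is capped only afterwards.

3 to 2. The C–I bond is cut. The free hydroxyl of 2 directs the electrophile to its para position, which is exactly the carbon between methoxy and propyl. The forward step must favour para over ortho attack and stop at one iodine.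

2 to 1. One O–CH3 bond is cut, leading to a commercial symmetric diol. The forward step is a mono-alkylation under statistical control, with recovery of unreacted 1.

## Other disconnections considered

Alternative 1: The cut runs through ring A itself, at the bond between its CH carbon (C5) and the pentyl-bearing carbon (C6) and at the bond between the acetyl-bearing carbon (C1) and C2.
- Forward key step: Stille coupling of 4-chloro-2,3-diisopropoxycyclobut-2-en-1-one A2 with (E)-4-(tributylstannyl)non-3-en-2-one A3 would give the alkenylcyclobutenone A4. On warming, A4 should open in a four-electron process and close in a six-electron process, then tautomerise to 1-(2-hydroxy-3,4-diisopropoxy-6-pentylphenyl)ethanone A1.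
- In favour: every substituent position of ring A is fixed by the connectivity of the fragments, and the acetyl group arrives inside A3. On this point the alternative is better than the chosen plan, which has to force an acetyl group onto a di-ortho-substituted carbon in step 7. It also avoids organolithium reagents next to benzyl ethers.
- Against: A1 has its free hydroxyl on O2, whereas the ester must sit on O3, and O3 and O4 carry identical isopropyl ethers. Reaching 13 would need a cyclobutenone with two different alkoxy groups placed regioselectively, benzylation of the chelated O2–H, and selective unmasking of O3. Stoichiometric tin is needed, and A2 and A3 each need their own preparation.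
- Comparison: on regiocontrol of ring A the two plans are equal (the chosen one relies on the symmetry of 6 and 9). On mechanism the pericyclic cascade is milder than two lithiations. On step economy the alternative is clearly longer to 13, and it leaves the ester problem untouched, so step 8 would still be needed.

Alternative 2: The cut removes the ring-to-pentyl and ring-to-acetyl bonds of ring A in one operation, leading to 5-chloro-1,2,3-trimethoxybenzene A6.
- Forward key step: pentyllithium A8 would deprotonate A6 next to chlorine, and loss of LiCl would give 3,4,5-trimethoxybenzyne A7. A second equivalent of A8 should add to the aryne carbon remote from the methoxy group, leaving (2,3,4-trimethoxy-6-pentylphenyl)lithium A9. Acetylation of A9 with the Weinreb acetamide used in step 7 would give 1-(2,3,4-trimethoxy-6-pentylphenyl)ethanone A5.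
- In favour: two C–C bonds and the whole carbon skeleton of ring A come from one flask and a simple arene. In skeletal step economy this is better than the chosen plan (one operation against four). The regiochemistry of addition is controlled by the inductive effect of the adjacent methoxy group, and the acyl transfer is the same chemistry as in step 7, so the plans are equal there.
- Against: the three oxygens of A5 are indistinguishable methyl ethers, while 16 must keep exactly one methyl ether, on ring B. Demethylation before coupling gives a triol whose alkylation order (O4, then O3, then the chelated O2) is the opposite of what is needed. Demethylation after coupling cannot spare the ring B ether or the ester. Excess A8 also competes with A9 for the amide, and A9 can add to A7.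
- Comparison: structurally the alternative fails on oxygen differentiation, which the chosen plan solves by symmetry and benzyl ethers. Mechanistically it is sound. Its early gain in steps would be used up by protecting-group repair.

Alternative 3: The cut is the ring B bond between the ester-bearing carbon and the propyl-bearing carbon, which unravels ring B into a chain on the ring A oxygen.
- Forward key step: 3-acetyl-2,6-bis(benzyloxy)-4-pentylphenyl 3,5,7-trioxodecanoate A11 would undergo intramolecular aldol addition of C2 to the C7 ketone, then dehydration and enolisation, to give 3-acetyl-2,6-bis(benzyloxy)-4-pentylphenyl 2,4-dihydroxy-6-propylbenzoate A10.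
- In favour: the hindered aryl-to-carbonyl bond is formed inside a six-membered transition state, with no coupling of two crowded partners, and no pressurised carbon monoxide or palladium is needed. On these two points the alternative is equal to or better than the chosen plan. It also follows the biosynthetic logic.
- Against: A10 has both ring B hydroxyls free, and 16 needs methylation of the ortho one only. The para hydroxyl is the more reactive and the ortho one is chelated, so a protection of O4 and a base-mediated methylation next to a migration-prone ester would be added. The aryloxy group of A11 is a good leaving group, so Claisen-type closure or pyrone formation with expulsion of the phenoxide of 13 competes with the aldol path. The ring A methyl ketone is a further aldol partner, and the triketo chain needs its own steps.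
- Comparison: structurally it builds the right skeleton but the wrong oxygen pattern, whereas the chosen plan fixes the methyl ether in step 1. Mechanistically its cyclisation mode is less controllable than carbon monoxide insertion. In step count it would be longer after the key step.

Key step: step 8

Remark: the connectivities of 4, 13 and 15 were checked atom by atom against 16 and need no correction. The change made is to the preparation of 13, where the acetyl group enters through bromine–lithium exchange and not through an acid-mediated acylation.

Remark: 16 has no stereocentre; adduct 12 is a transient racemate whose stereocentre disappears at work-up. Carbon monoxide is counted as reactant 14.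

## Route

Step 1
Reactants: 1 5-propylresorcinol (5-propylbenzene-1,3-diol)
Product: 2 3-methoxy-5-propylphenol
Conditions: MeI (1.0 equiv), K2CO3 (1.1 equiv), acetone, reflux
Reagents that add atoms: iodomethane, CI
Why: Williamson mono-O-methylation under statistical control; with the alkylating agent limiting, the mono-ether should be the main product and is separated from the dimethyl ether and from unreacted 1, which is recycled.

Step 2
Reactants: 2 3-methoxy-5-propylphenol
Product: 3 4-iodo-3-methoxy-5-propylphenol
Conditions: NIS (1.0 equiv), TsOH·H2O (10 mol%), MeCN, −20 → 0 °C
Reagents that add atoms: N-iodosuccinimide, O=C1CCC(=O)N1I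
Why: Electrophilic aromatic iodination; the free hydroxyl is the strongest donor and should direct the bulky iodinating agent to its para position (also ortho to methoxy), while the carbon between the two oxygens is the most shielded; one equivalent at low temperature should limit di-iodination.

Step 3
Reactants: 3 4-iodo-3-methoxy-5-propylphenol
Product: 4 5-(benzyloxy)-2-iodo-1-methoxy-3-propylbenzene
Conditions: BnBr (1.1 equiv), K2CO3, DMF, rt
Reagents that add atoms: benzyl bromide, BrCc1ccccc1
Why: Williamson etherification of the only phenol; the aryl iodide is inert to carbonate, and the benzyl ether can be removed at the end beside the methyl ether.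

Step 4
Reactants: 5 olivetol (5-pentylbenzene-1,3-diol)
Product: 6 1,3-bis(benzyloxy)-5-pentylbenzene
Conditions: BnBr (2.3 equiv), K2CO3 (3 equiv), acetone, reflux
Reagents that add atoms: benzyl bromide, BrCc1ccccc1
Why: Double Williamson etherification; the two benzyloxy groups protect the future O2 and O4 of ring A and serve as a pair of directing groups for the next step.

Step 5
Reactants: 6 1,3-bis(benzyloxy)-5-pentylbenzene
Product: 9 2,6-bis(benzyloxy)-4-pentylphenol, via C2-aryllithium 7 (not isolated), via dimethyl arylboronate 8 (not isolated)
Conditions: n-BuLi (1.2 equiv), THF, 0 °C → rt; B(OMe)3 (2 equiv), −78 °C → rt; AcOH, 30% H2O2, 0 °C → rt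
Reagents that add atoms: n-butyllithium, [Li]CCCC (lithium in 7); trimethyl borate, COB(OC)OC (boron in 8); hydrogen peroxide, OO
Why: Directed ortho-metalation at the carbon flanked by two coordinating ether oxygens, borylation of the aryllithium, and oxidative 1,2-migration of the aryl group from boron to oxygen; the acidic peroxide medium spares the air-sensitive electron-rich phenoxide.

Step 6
Reactants: 9 2,6-bis(benzyloxy)-4-pentylphenol
Product: 10 2,6-bis(benzyloxy)-3-bromo-4-pentylphenol
Conditions: NBS (1.0 equiv), MeCN, −20 → 0 °C, dark
Reagents that add atoms: N-bromosuccinimide, O=C1CCC(=O)N1Br
Why: Electrophilic aromatic bromination; the only open ring positions are two equivalent carbons, each ortho to one benzyloxy group and para to the other, so a single regioisomer is possible, and one equivalent in the cold should prevent a second bromination.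

Step 7
Reactants: 10 2,6-bis(benzyloxy)-3-bromo-4-pentylphenol
Product: 13 1-[2,4-bis(benzyloxy)-3-hydroxy-6-pentylphenyl]ethanone, via dilithio phenoxide 11 (not isolated), via tetrahedral amide adduct 12 (not isolated)
Conditions: n-BuLi (2.2 equiv), THF, −78 °C; MeC(O)N(OMe)Me (1.5 equiv), −78 → 0 °C; 1 M HCl
Reagents that add atoms: n-butyllithium, [Li]CCCC (lithium in 11 and 12); N-methoxy-N-methylacetamide, CC(=O)N(C)OC
Why: The first equivalent of base forms the lithium phenoxide and the second effects bromine–lithium exchange; the aryllithium undergoes Weinreb ketone synthesis, the chelated adduct 12 collapsing to the ketone only at work-up, so over-addition is excluded and the phenoxide needs no protection.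

Step 8
Reactants: 4 5-(benzyloxy)-2-iodo-1-methoxy-3-propylbenzene, 13 1-[2,4-bis(benzyloxy)-3-hydroxy-6-pentylphenyl]ethanone, 14 carbon monoxide
Product: 15 3-acetyl-2,6-bis(benzyloxy)-4-pentylphenyl 4-(benzyloxy)-2-methoxy-6-propylbenzoate
Conditions: Pd(OAc)2 (5 mol%), Xantphos (7.5 mol%), Et3N (3 equiv), CO (3 bar), 4 Å MS, toluene, 90 °C
Reagents that add atoms: none
Why: Pd(OAc)2 is reduced in the flask to zerovalent palladium held by Xantphos, which adds oxidatively to the C–I bond of 4; the iodide is chosen because this carbon is flanked by methoxy and propyl and the weak carbon–iodine bond keeps the addition fast. Carbon monoxide 14 then coordinates and inserts to give an aroyl divalent palladium species, in which the reacting carbon has moved one atom away from the two ortho groups. Et3N converts 13 into its phenoxide, which displaces iodide on the metal (or attacks the acyl carbon directly), and C–O reductive elimination releases 15 and returns zerovalent palladium. The closest known reaction type is the palladium-catalysed aryloxycarbonylation (carbonylative esterification) of aryl halides with phenols. No ring is closed and no stereocentre is formed, so only chemoselectivity is at stake. Insertion of carbon monoxide must come before C–O bond formation: the wide bite angle of Xantphos and a few bar of carbon monoxide favour the acyl complex, and direct aryl–oxygen elimination from so hindered an aryl palladium phenoxide is slow in any case. Site selectivity is secured by the substrate, since O3 is the only free hydroxyl of 13 (O2 and O4 are benzylated) and Et3N is too weak to enolise the methyl ketone towards arylation. Molecular sieves keep water from intercepting the aroyl complex as the carboxylic acid.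

Step 9
Reactants: 15 3-acetyl-2,6-bis(benzyloxy)-4-pentylphenyl 4-(benzyloxy)-2-methoxy-6-propylbenzoate
Product: 16 3-acetyl-2,6-dihydroxy-4-pentylphenyl 4-hydroxy-2-methoxy-6-propylbenzoate
Conditions: H2 (1 atm), 10% Pd/C, EtOAc, rt
Reagents that add atoms: none
Why: Catalytic hydrogenolysis of three aryl benzyl ethers under neutral conditions; the aryl ester, the methyl ether and the hindered, chelated aryl ketone should survive, and the absence of base avoids acyl migration from O3 to the freed neighbouring hydroxyls.

## Compound list

1 | 5-propylresorcinol (5-propylbenzene-1,3-diol) | CCCc1cc(O)cc(O)c1 | starting material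
2 | 3-methoxy-5-propylphenol | CCCc1cc(O)cc(OC)c1 | intermediate
3 | 4-iodo-3-methoxy-5-propylphenol | CCCc1cc(O)cc(OC)c1I | intermediate
4 | 5-(benzyloxy)-2-iodo-1-methoxy-3-propylbenzene | CCCc1cc(OCc2ccccc2)cc(OC)c1I | intermediate
5 | olivetol (5-pentylbenzene-1,3-diol) | CCCCCc1cc(O)cc(O)c1 | starting material
6 | 1,3-bis(benzyloxy)-5-pentylbenzene | CCCCCc1cc(OCc2ccccc2)cc(OCc2ccccc2)c1 | intermediate
7 | [2,6-bis(benzyloxy)-4-pentylphenyl]lithium (not isolated) | CCCCCc1cc(OCc2ccccc2)c([Li])c(OCc2ccccc2)c1 | intermediate
8 | dimethyl [2,6-bis(benzyloxy)-4-pentylphenyl]boronate (not isolated) | CCCCCc1cc(OCc2ccccc2)c(B(OC)OC)c(OCc2ccccc2)c1 | intermediate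
9 | 2,6-bis(benzyloxy)-4-pentylphenol | CCCCCc1cc(OCc2ccccc2)c(O)c(OCc2ccccc2)c1 | intermediate
10 | 2,6-bis(benzyloxy)-3-bromo-4-pentylphenol | CCCCCc1cc(OCc2ccccc2)c(O)c(OCc2ccccc2)c1Br | intermediate
11 | lithium 2,6-bis(benzyloxy)-3-lithio-4-pentylphenolate (not isolated) | CCCCCc1cc(OCc2ccccc2)c(O[Li])c(OCc2ccccc2)c1[Li] | intermediate
12 | dilithium salt of 1-[2,4-bis(benzyloxy)-3-hydroxy-6-pentylphenyl]-1-[methoxy(methyl)amino]ethanol, racemic (not isolated) | CCCCCc1cc(OCc2ccccc2)c(O[Li])c(OCc2ccccc2)c1C(C)(O[Li])N(C)OC | intermediate
13 | 1-[2,4-bis(benzyloxy)-3-hydroxy-6-pentylphenyl]ethanone | CCCCCc1cc(OCc2ccccc2)c(O)c(OCc2ccccc2)c1C(C)=O | intermediate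
14 | carbon monoxide | [C-]#[O+] | starting material
15 | 3-acetyl-2,6-bis(benzyloxy)-4-pentylphenyl 4-(benzyloxy)-2-methoxy-6-propylbenzoate | CCCCCc1cc(OCc2ccccc2)c(OC(=O)c2c(CCC)cc(OCc3ccccc3)cc2OC)c(OCc2ccccc2)c1C(C)=O | intermediate
16 | 3-acetyl-2,6-dihydroxy-4-pentylphenyl 4-hydroxy-2-methoxy-6-propylbenzoate | CCCCCc1cc(O)c(OC(=O)c2c(CCC)cc(O)cc2OC)c(O)c1C(C)=O | target

## Step count and risk

Total: 9 steps. Longest linear sequence: 6 steps (steps 4, 5, 6, 7, 8, 9); the ring B branch (steps 1 to 3) joins at step 8.

Step 8 (key step). The capture of the hindered aroyl palladium species by a hindered phenoxide may be slow. Hydrodeiodination, hydrolysis of the acyl complex by traces of water, or aggregation of the catalyst under carbon monoxide could then take over. Fallback: the same two bonds are made one after the other without palladium. The fallback sets out from 4: iodine–lithium exchange (n-BuLi, THF, −78 °C) gives [4-(benzyloxy)-2-methoxy-6-propylphenyl]lithium F1, which is quenched with CO2 and acidified to 4-(benzyloxy)-2-methoxy-6-propylbenzoic acid F2. (COCl)2 with catalytic DMF in CH2Cl2 gives 4-(benzyloxy)-2-methoxy-6-propylbenzoyl chloride F3, which acylates 13 (Et3N, catalytic DMAP, CH2Cl2). The route is rejoined at 15.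

Step 2. Attack ortho to the hydroxyl (para to the methoxy group) or a second iodination may compete, leading to poor regioselectivity. Fallback: the fallback sets out from 2 and uses the high para preference of nitrosation. NaNO2 in aqueous HCl/EtOH at 0 °C should give 3-methoxy-4-nitroso-5-propylphenol F4, and Na2S2O4 reduces it to 4-amino-3-methoxy-5-propylphenol F5. Diazotisation (NaNO2, HCl, 0 °C) gives 4-hydroxy-2-methoxy-6-propylbenzenediazonium chloride F6, and KI displaces nitrogen. The route is rejoined at 3.

Step 5. Deprotonation at a benzylic OCH2 followed by Wittig rearrangement, or incomplete ring metalation, may erode the lithiation. Fallback: the fallback sets out from 5 and places a halogen at the central carbon first. I2 and NaHCO3 in water/THF at 0 °C should give 2-iodo-5-pentylbenzene-1,3-diol F7, and BnBr with K2CO3 gives 1,3-bis(benzyloxy)-2-iodo-5-pentylbenzene F8. Iodine–lithium exchange with n-BuLi at −78 °C then generates 7 in the cold, where rearrangement has no time to occur. The route is rejoined at 7 and continues to 9 as in step 5.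

Step 6. Oxidation of the electron-rich free phenol, ipso attack at a substituted carbon, or over-bromination may compete with clean substitution. Fallback: the fallback sets out from 9 and masks the phenol as an ester. Ac2O and pyridine give 2,6-bis(benzyloxy)-4-pentylphenyl acetate F9, NBS in MeCN gives 2,6-bis(benzyloxy)-3-bromo-4-pentylphenyl acetate F10, and K2CO3 in MeOH removes the acetate. The route is rejoined at 10.

Step 7. Proton transfer from the acetyl CH3 of the amide to the hindered aryllithium (net loss of bromine without acylation), or sluggish exchange on the phenoxide, may lower conversion. Fallback: the fallback sets out from 9, bypasses 10 and uses no organometallic reagent. Acetyl trifluoroacetate made from AcOH and (CF3CO)2O in CH2Cl2 at 0 °C to rt, with no Lewis acid that would threaten the benzyl ethers, should acetylate both the oxygen and the one activated ring carbon. This gives 3-acetyl-2,6-bis(benzyloxy)-4-pentylphenyl acetate F11, and K2CO3 in MeOH cleaves the aryl acetate. The route is rejoined at 13.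

Step 9. Over-reduction of the aryl ketone, incomplete cleavage of the two hindered ring A ethers, or acyl migration on prolonged reaction may occur. Fallback: the fallback sets out from 15 and replaces hydrogenolysis by Lewis-acid debenzylation with a cation scavenger (BCl3, pentamethylbenzene, CH2Cl2, −78 °C), kept cold so that the methyl ether is spared. It makes no new compound (F0). The route is rejoined at 16.

## Further compounds

F1 | step 8 | [4-(benzyloxy)-2-methoxy-6-propylphenyl]lithium | CCCc1cc(OCc2ccccc2)cc(OC)c1[Li]
F2 | step 8 | 4-(benzyloxy)-2-methoxy-6-propylbenzoic acid | CCCc1cc(OCc2ccccc2)cc(OC)c1C(=O)O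
F3 | step 8 | 4-(benzyloxy)-2-methoxy-6-propylbenzoyl chloride | CCCc1cc(OCc2ccccc2)cc(OC)c1C(Cl)=O
F4 | step 2 | 3-methoxy-4-nitroso-5-propylphenol | CCCc1cc(O)cc(OC)c1N=O
F5 | step 2 | 4-amino-3-methoxy-5-propylphenol | CCCc1cc(O)cc(OC)c1N
F6 | step 2 | 4-hydroxy-2-methoxy-6-propylbenzenediazonium chloride | CCCc1cc(O)cc(OC)c1[N+]#N.[Cl-]
F7 | step 5 | 2-iodo-5-pentylbenzene-1,3-diol | CCCCCc1cc(O)c(I)c(O)c1
F8 | step 5 | 1,3-bis(benzyloxy)-2-iodo-5-pentylbenzene | CCCCCc1cc(OCc2ccccc2)c(I)c(OCc2ccccc2)c1
F9 | step 6 | 2,6-bis(benzyloxy)-4-pentylphenyl acetate | CCCCCc1cc(OCc2ccccc2)c(OC(C)=O)c(OCc2ccccc2)c1
F10 | step 6 | 2,6-bis(benzyloxy)-3-bromo-4-pentylphenyl acetate | CCCCCc1cc(OCc2ccccc2)c(OC(C)=O)c(OCc2ccccc2)c1Br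
F11 | step 7 | 3-acetyl-2,6-bis(benzyloxy)-4-pentylphenyl acetate | CCCCCc1cc(OCc2ccccc2)c(OC(C)=O)c(OCc2ccccc2)c1C(C)=O
F0 | step 9 | none | none
A1 | alternative 1 | 1-(2-hydroxy-3,4-diisopropoxy-6-pentylphenyl)ethanone | CCCCCc1cc(OC(C)C)c(OC(C)C)c(O)c1C(C)=O
A2 | alternative 1 | 4-chloro-2,3-diisopropoxycyclobut-2-en-1-one (racemic) | CC(C)OC1=C(OC(C)C)C(Cl)C1=O
A3 | alternative 1 | (E)-4-(tributylstannyl)non-3-en-2-one | CCCCC/C(=C\C(C)=O)[Sn](CCCC)(CCCC)CCCC
A4 | alternative 1 | (E)-4-(2,3-diisopropoxy-4-oxocyclobut-2-en-1-yl)non-3-en-2-one (racemic) | CCCCC/C(=C\C(C)=O)C1C(=O)C(OC(C)C)=C1OC(C)C
A5 | alternative 2 | 1-(2,3,4-trimethoxy-6-pentylphenyl)ethanone | CCCCCc1cc(OC)c(OC)c(OC)c1C(C)=O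
A6 | alternative 2 | 5-chloro-1,2,3-trimethoxybenzene | COc1cc(Cl)cc(OC)c1OC
A7 | alternative 2 | 3,4,5-trimethoxybenzyne | COC1=C(OC)C(OC)=CC#C1
A8 | alternative 2 | pentyllithium | [Li]CCCCC
A9 | alternative 2 | (2,3,4-trimethoxy-6-pentylphenyl)lithium | [Li]c1c(CCCCC)cc(OC)c(OC)c1OC
A10 | alternative 3 | 3-acetyl-2,6-bis(benzyloxy)-4-pentylphenyl 2,4-dihydroxy-6-propylbenzoate | CCCCCc1cc(OCc2ccccc2)c(OC(=O)c2c(CCC)cc(O)cc2O)c(OCc2ccccc2)c1C(C)=O
A11 | alternative 3 | 3-acetyl-2,6-bis(benzyloxy)-4-pentylphenyl 3,5,7-trioxodecanoate | CCCCCc1cc(OCc2ccccc2)c(OC(=O)CC(=O)CC(=O)CC(=O)CCC)c(OCc2ccccc2)c1C(C)=O
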